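**Plan**
1. Retrosynthesis: remove the three MOM ethers; undo a 1,2-acyl shift in the pyranone ring of the flavanone (C3–C4 bond), which leads back to the five-membered ring of a racemic 2-(iodomethyl)-2-phenylbenzofuran-3(2H)-one; then cut C2–CH2I (enolate alkylation), the aryl C6–pyranone C3 bond (Negishi), the O1–C2 and C2–C3 bonds of the furan ring ([4+1] of a salicylaldehyde with a benzyl sulfonium ylide) and the C8–prenyl bond (Claisen from O1).
2. Forward: 4-hydroxy-2-pyranone by lactonisation, then bromide and MOM ether; phloroglucinaldehyde → bis-MOM salicylaldehyde → prenyl by O-to-C Claisen → dihydrobenzofuranol (five-membered ring) → pyranone coupled at the last aromatic C–H → ketone → quaternary iodide → six-membered ring by ring expansion → deprotection.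
3. Enabling feature: in the flavanone the C4 carbonyl is one carbon away from C2, and C2 carries phenyl and O1. A CH2 radical on C2 of the benzofuranone can therefore add to C3=O, and the C2–C3 bond can break to leave a tertiary, benzylic, α-oxygenated radical at C2 of the six-membered ring.
4. Regiochemistry: O1 is singled out by symmetry, directs the prenyl group to C8 and is then tied into the five-membered ring; the expansion moves only a C–C bond, so O1 stays next to C8 and the pyranone stays between the two protected hydroxyls.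
5. Stereochemistry: C2 is the only stereocenter and arises in the key step; both enantiomers of the iodide give one planar radical, which a homochiral thiol reduces on one face (stereoconvergent). The C2/C3 centres of the dihydrobenzofuranol are transient.

Key step: step 14

Remark: the facial sense of hydrogen transfer from the D-gluco thiol in step 14 is taken to be the one that gives 2S; if the intrinsic preference is opposite, a thiol of opposite handedness (from L-glucose, or a D-cysteine peptide thiol) takes its place.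
Remark: compounds 20 to 26 carry a hindered aryl–pyranone axis and may appear as rotamer mixtures; the axis is not a stereo element of the target.

**Route**

Step 1
Reactants: 1 methyl 3-oxopentanoate; 2 N-methoxy-N-methylpropanamide
Product: 4 methyl 4-methyl-3,5-dioxoheptanoate, via sodium lithium dienolate 3 (not isolated)
Conditions: 1 (2 equiv), NaH, THF, 0 °C; n-BuLi, 0 °C; 2 (1 equiv), −78 to 0 °C; aq. HCl
Reagents that add atoms: none
Why: γ-acylation of a β-keto ester dianion (Weiler dianion) by a Weinreb amide; the terminal carbanion attacks, the chelated adduct prevents over-addition, and the excess dianion takes up the acidic proton of the product.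

Step 2
Reactants: 4 methyl 4-methyl-3,5-dioxoheptanoate
Product: 5 6-ethyl-4-hydroxy-5-methyl-2H-pyran-2-one
Conditions: DBU, toluene, reflux; aq. HCl
Reagents that add atoms: none
Why: base-induced lactonisation of a 3,5-diketo ester (the C5 enol oxygen attacks the ester, 6-exo-trig acyl substitution, loss of methanol), a standard 4-hydroxy-2-pyranone synthesis.

Step 3
Reactants: 5 6-ethyl-4-hydroxy-5-methyl-2H-pyran-2-one
Product: 6 3-bromo-6-ethyl-4-hydroxy-5-methyl-2H-pyran-2-one
Conditions: NBS, CH2Cl2, 0 °C to rt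
Reagents that add atoms: N-bromosuccinimide, O=C1CCC(=O)N1Br
Why: electrophilic bromination of the vinylogous acid at C3, the only nucleophilic ring CH.

Step 4
Reactants: 6 3-bromo-6-ethyl-4-hydroxy-5-methyl-2H-pyran-2-one
Product: 7 3-bromo-6-ethyl-4-(methoxymethoxy)-5-methyl-2H-pyran-2-one
Conditions: MOMCl, i-Pr2NEt, CH2Cl2, 0 °C
Reagents that add atoms: chloromethyl methyl ether, COCCl
Why: O-alkylation of the acidic 4-hydroxyl with the hard chloromethyl ether gives the 4-alkoxy-2-pyranone and masks the acidic proton for the organozinc step.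

Step 5
Reactants: 8 2,4,6-trihydroxybenzaldehyde
Product: 9 2-hydroxy-4,6-bis(methoxymethoxy)benzaldehyde
Conditions: MOMCl (2.2 equiv), i-Pr2NEt, CH2Cl2, 0 °C
Reagents that add atoms: chloromethyl methyl ether, COCCl
Why: acetalisation of the para hydroxyl and of one of the two equivalent ortho hydroxyls; the remaining ortho hydroxyl is hydrogen-bonded to the aldehyde and stays free, so the oxygen that becomes O1 is singled out by symmetry.

Step 6
Reactants: 10 2-methylbut-3-en-2-ol
Product: 11 tert-butyl 2-methylbut-3-en-2-yl carbonate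
Conditions: n-BuLi, THF, −78 °C; Boc2O, to rt; aq. NH4Cl
Reagents that add atoms: di-tert-butyl dicarbonate, CC(C)(C)OC(=O)OC(=O)OC(C)(C)C
Why: acylation of the lithium alkoxide of the tertiary allylic alcohol, the usual preparation of this reverse-prenylation reagent.

Step 7
Reactants: 9 2-hydroxy-4,6-bis(methoxymethoxy)benzaldehyde; 11 tert-butyl 2-methylbut-3-en-2-yl carbonate
Product: 12 4,6-bis(methoxymethoxy)-2-[(2-methylbut-3-en-2-yl)oxy]benzaldehyde
Conditions: Pd(PPh3)4 (3 mol%), THF, 0 °C
Reagents that add atoms: none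
Why: Tsuji–Trost O-allylation under zerovalent palladium; ionisation with loss of CO2 gives the 1,1-dimethyl π-allyl complex and tert-butoxide, and the phenoxide attacks the more substituted terminus at low temperature to give the tertiary ether.

Step 8
Reactants: 12 4,6-bis(methoxymethoxy)-2-[(2-methylbut-3-en-2-yl)oxy]benzaldehyde
Product: 13 2-hydroxy-4,6-bis(methoxymethoxy)-3-(3-methylbut-2-en-1-yl)benzaldehyde
Conditions: toluene, 110 °C
Reagents that add atoms: none
Why: aromatic Claisen rearrangement ([3,3]) into the only free ortho position places the normal prenyl group on the carbon that becomes C8 and returns the free O1–H.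

Step 9
Reactants: 14 benzyl bromide; 15 tetrahydrothiophene
Product: 16 1-benzyltetrahydrothiophen-1-ium bromide
Conditions: acetone, rt
Reagents that add atoms: none
Why: SN2 alkylation of the sulfide; the sulfonium salt precipitates.

Step 10
Reactants: 13 2-hydroxy-4,6-bis(methoxymethoxy)-3-(3-methylbut-2-en-1-yl)benzaldehyde; 16 1-benzyltetrahydrothiophen-1-ium bromide
Product: 17 (2S*,3R*)-4,6-bis(methoxymethoxy)-7-(3-methylbut-2-en-1-yl)-2-phenyl-2,3-dihydro-1-benzofuran-3-ol (racemic trans)
Conditions: KOt-Bu (2.5 equiv), THF, −20 °C to rt; aq. NH4Cl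
Reagents that add atoms: none
Why: Corey–Chaykovsky-type [4+1] annulation; the benzylide adds to the aldehyde carbon and the ortho phenoxide closes the five-membered ring at the benzylic carbon with loss of tetrahydrothiophene, the trans relation of C2 and C3 being expected but without consequence because C3 is oxidised and C2 is later made planar.

Step 11
Reactants: 17 (2S*,3R*)-4,6-bis(methoxymethoxy)-7-(3-methylbut-2-en-1-yl)-2-phenyl-2,3-dihydro-1-benzofuran-3-ol; 7 3-bromo-6-ethyl-4-(methoxymethoxy)-5-methyl-2H-pyran-2-one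
Product: 20 6-ethyl-3-[(2S*,3R*)-3-hydroxy-4,6-bis(methoxymethoxy)-7-(3-methylbut-2-en-1-yl)-2-phenyl-2,3-dihydro-1-benzofuran-5-yl]-4-(methoxymethoxy)-5-methyl-2H-pyran-2-one, via C5-lithio lithium alkoxide 18 (not isolated), via arylzinc chloride 19 (not isolated)
Conditions: n-BuLi (2.3 equiv), THF, −20 to 0 °C; ZnCl2, 0 °C to rt; 7, Pd2(dba)3 (2 mol%), SPhos (8 mol%), 60 °C; aq. NH4Cl
Reagents that add atoms: none
Why: directed ortho-lithiation between the two OMOM groups at the only aromatic C–H (C3 is kept at the alcohol level, as its lithium alkoxide, for exactly this step), transmetalation to zinc, and Negishi coupling under zerovalent palladium with a dialkylbiarylphosphine suited to doubly ortho-substituted partners.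

Step 12
Reactants: 20 6-ethyl-3-[(2S*,3R*)-3-hydroxy-4,6-bis(methoxymethoxy)-7-(3-methylbut-2-en-1-yl)-2-phenyl-2,3-dihydro-1-benzofuran-5-yl]-4-(methoxymethoxy)-5-methyl-2H-pyran-2-one
Product: 21 6-ethyl-4-(methoxymethoxy)-3-[4,6-bis(methoxymethoxy)-7-(3-methylbut-2-en-1-yl)-3-oxo-2-phenyl-2,3-dihydro-1-benzofuran-5-yl]-5-methyl-2H-pyran-2-one (racemic)
Conditions: Dess–Martin periodinane, CH2Cl2, 0 °C to rt, argon
Reagents that add atoms: none
Why: Dess–Martin oxidation of the benzylic secondary alcohol unmasks the ketone that the ring expansion needs; the product is kept under argon because the C2–H is now acidic and prone to autoxidation.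

Step 13
Reactants: 21 6-ethyl-4-(methoxymethoxy)-3-[4,6-bis(methoxymethoxy)-7-(3-methylbut-2-en-1-yl)-3-oxo-2-phenyl-2,3-dihydro-1-benzofuran-5-yl]-5-methyl-2H-pyran-2-one
Product: 22 6-ethyl-3-[2-(iodomethyl)-4,6-bis(methoxymethoxy)-7-(3-methylbut-2-en-1-yl)-3-oxo-2-phenyl-2,3-dihydro-1-benzofuran-5-yl]-4-(methoxymethoxy)-5-methyl-2H-pyran-2-one (racemic)
Conditions: CH2I2 (8 equiv), Cs2CO3, DMF, rt, dark, argon
Reagents that add atoms: diiodomethane, ICI
Why: C-alkylation of the soft, phenyl-stabilised enolate at C2 with diiodomethane, as in the standard preparation of Dowd–Beckwith substrates; the neopentyl iodide formed resists a second substitution and the quaternary centre is racemic by design.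

Step 14
Reactants: 22 6-ethyl-3-[2-(iodomethyl)-4,6-bis(methoxymethoxy)-7-(3-methylbut-2-en-1-yl)-3-oxo-2-phenyl-2,3-dihydro-1-benzofuran-5-yl]-4-(methoxymethoxy)-5-methyl-2H-pyran-2-one
Product: 26 (2S)-6-[6-ethyl-4-(methoxymethoxy)-5-methyl-2-oxo-2H-pyran-3-yl]-5,7-bis(methoxymethoxy)-8-(3-methylbut-2-en-1-yl)-2-phenyl-2,3-dihydro-4H-chromen-4-one, via primary alkyl radical 23 (not isolated), via cyclopropyloxy radical 24 (not isolated), via C2 benzylic radical 25 (not isolated)
Conditions: Ph3SiH (2 equiv, slow addition), 2,3,4,6-tetra-O-acetyl-1-thio-β-D-glucopyranose (10 mol%), di-tert-butyl hyponitrite (5 mol%), 1,4-dioxane–hexane, 50 °C, 0.01 M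
Reagents that add atoms: none
Why: Proposed new method: a Dowd–Beckwith ring expansion ended by enantioselective hydrogen transfer, in which Ph3Si• takes iodine from 22, the primary radical 23 adds to the C3 carbonyl of the five-membered ring, and the cyclopropyloxy radical 24 opens by β-scission of the old C2–C3 bond, so that the six-membered ring arises by a net 1,2-acyl shift and the spin ends at C2 in the tertiary, benzylic, α-oxygenated radical 25. The closest known reaction types are the tin- or silane-mediated Dowd–Beckwith expansion of α-halomethyl cyclic ketones and the polarity-reversal catalysis of silane reductions by homochiral carbohydrate thiols, which transfer hydrogen enantioselectively to cyclic α-oxygenated tertiary radicals; their union, and a benzylic radical as the acceptor, are new. The only ring closure is the 3-exo-trig attack of CH2• on C=O, and the six-membered ring is not closed but appears when the bond shared by the two rings of the bicycle breaks. The new stereocenter C2 is under reagent control: both enantiomers of 22 give the same planar radical 25, and the thiol S–H, polarity-matched with this electron-rich radical as Si–H is not, delivers hydrogen to one face, taken to give 2S. The step needs rearrangement before reduction of 23 (secured by the poor hydrogen-donor ability of Ph3SiH, the low thiol concentration and high dilution), 1,2-acyl over 1,2-phenyl shift (carbonyl addition is the faster 3-exo process and leads to the more stabilised radical), and β-scission towards C2 and not towards the aryl carbon (only the former gives a stabilised radical). Iodine abstraction by silyl radicals is far faster than their addition to the remote prenyl and pyranone double bonds, and back-abstraction of the new C2–H by thiyl radicals is held down by excess silane and by stopping at full conversion.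

Step 15
Reactants: 26 (2S)-6-[6-ethyl-4-(methoxymethoxy)-5-methyl-2-oxo-2H-pyran-3-yl]-5,7-bis(methoxymethoxy)-8-(3-methylbut-2-en-1-yl)-2-phenyl-2,3-dihydro-4H-chromen-4-one
Product: 27 (2S)-6-(6-ethyl-4-hydroxy-5-methyl-2-oxo-2H-pyran-3-yl)-5,7-dihydroxy-8-(3-methylbut-2-en-1-yl)-2-phenyl-2,3-dihydro-4H-chromen-4-one
Conditions: HCl (3 M aq.), MeOH, 40 °C, short reaction time
Reagents that add atoms: none
Why: acid-catalysed cleavage of the three MOM acetals (transacetalisation to dimethoxymethane) under mild conditions that leave C2 untouched, since flavanone racemisation runs through base-induced ring opening, and that are short enough to avoid cyclisation of the prenyl group onto the 7-OH.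

**Compound list**
1 | methyl 3-oxopentanoate | CCC(=O)CC(=O)OC | starting material
2 | N-methoxy-N-methylpropanamide | CCC(=O)N(C)OC | starting material
3 | sodium lithium dienolate of 1 | CC=C([O-])C=C([O-])OC.[Na+].[Li+] | intermediate
4 | methyl 4-methyl-3,5-dioxoheptanoate | CCC(=O)C(C)C(=O)CC(=O)OC | intermediate
5 | 6-ethyl-4-hydroxy-5-methyl-2H-pyran-2-one | CCc1oc(=O)cc(O)c1C | intermediate
6 | 3-bromo-6-ethyl-4-hydroxy-5-methyl-2H-pyran-2-one | CCc1oc(=O)c(Br)c(O)c1C | intermediate
7 | 3-bromo-6-ethyl-4-(methoxymethoxy)-5-methyl-2H-pyran-2-one | CCc1oc(=O)c(Br)c(OCOC)c1C | intermediate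
8 | 2,4,6-trihydroxybenzaldehyde | O=Cc1c(O)cc(O)cc1O | starting material
9 | 2-hydroxy-4,6-bis(methoxymethoxy)benzaldehyde | O=Cc1c(O)cc(OCOC)cc1OCOC | intermediate
10 | 2-methylbut-3-en-2-ol | C=CC(C)(C)O | starting material
11 | tert-butyl 2-methylbut-3-en-2-yl carbonate | C=CC(C)(C)OC(=O)OC(C)(C)C | intermediate
12 | 4,6-bis(methoxymethoxy)-2-[(2-methylbut-3-en-2-yl)oxy]benzaldehyde | O=Cc1c(OC(C)(C)C=C)cc(OCOC)cc1OCOC | intermediate
13 | 2-hydroxy-4,6-bis(methoxymethoxy)-3-(3-methylbut-2-en-1-yl)benzaldehyde | O=Cc1c(O)c(CC=C(C)C)c(OCOC)cc1OCOC | intermediate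
14 | benzyl bromide | BrCc1ccccc1 | starting material
15 | tetrahydrothiophene | C1CCSC1 | starting material
16 | 1-benzyltetrahydrothiophen-1-ium bromide | C1CC[S+](C1)Cc1ccccc1.[Br-] | intermediate
17 | (2S*,3R*)-4,6-bis(methoxymethoxy)-7-(3-methylbut-2-en-1-yl)-2-phenyl-2,3-dihydro-1-benzofuran-3-ol (racemic trans; one enantiomer drawn) | O[C@@H]1c2c(OCOC)cc(OCOC)c(CC=C(C)C)c2O[C@H]1c1ccccc1 | intermediate
18 | C5-lithio lithium alkoxide of 17 (racemic; one enantiomer drawn) | [Li]O[C@@H]1c2c(OCOC)c([Li])c(OCOC)c(CC=C(C)C)c2O[C@H]1c1ccccc1 | intermediate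
19 | C5 arylzinc chloride of 17 as lithium alkoxide (racemic; one enantiomer drawn) | [Li]O[C@@H]1c2c(OCOC)c([Zn]Cl)c(OCOC)c(CC=C(C)C)c2O[C@H]1c1ccccc1 | intermediate
20 | 6-ethyl-3-[(2S*,3R*)-3-hydroxy-4,6-bis(methoxymethoxy)-7-(3-methylbut-2-en-1-yl)-2-phenyl-2,3-dihydro-1-benzofuran-5-yl]-4-(methoxymethoxy)-5-methyl-2H-pyran-2-one (racemic; one enantiomer drawn) | O[C@@H]1c2c(OCOC)c(-c3c(OCOC)c(C)c(CC)oc3=O)c(OCOC)c(CC=C(C)C)c2O[C@H]1c1ccccc1 | intermediate
21 | 6-ethyl-4-(methoxymethoxy)-3-[4,6-bis(methoxymethoxy)-7-(3-methylbut-2-en-1-yl)-3-oxo-2-phenyl-2,3-dihydro-1-benzofuran-5-yl]-5-methyl-2H-pyran-2-one (racemic) | O=C1c2c(OCOC)c(-c3c(OCOC)c(C)c(CC)oc3=O)c(OCOC)c(CC=C(C)C)c2OC1c1ccccc1 | intermediate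
22 | 6-ethyl-3-[2-(iodomethyl)-4,6-bis(methoxymethoxy)-7-(3-methylbut-2-en-1-yl)-3-oxo-2-phenyl-2,3-dihydro-1-benzofuran-5-yl]-4-(methoxymethoxy)-5-methyl-2H-pyran-2-one (racemic) | O=C1c2c(OCOC)c(-c3c(OCOC)c(C)c(CC)oc3=O)c(OCOC)c(CC=C(C)C)c2OC1(CI)c1ccccc1 | intermediate
23 | primary alkyl radical from 22 (CH2• on C2 of the benzofuranone) | O=C1c2c(OCOC)c(-c3c(OCOC)c(C)c(CC)oc3=O)c(OCOC)c(CC=C(C)C)c2OC1([CH2])c1ccccc1 | intermediate
24 | cyclopropyloxy radical (cyclopropane fused across C2–C3 of the dihydrobenzofuran, O• on C3) | [O]C12CC1(c1ccccc1)Oc1c(CC=C(C)C)c(OCOC)c(-c3c(OCOC)c(C)c(CC)oc3=O)c(OCOC)c12 | intermediate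
25 | C2 radical of the protected chroman-4-one | O=C1C[C](c2ccccc2)Oc2c(CC=C(C)C)c(OCOC)c(-c3c(OCOC)c(C)c(CC)oc3=O)c(OCOC)c12 | intermediate
26 | (2S)-6-[6-ethyl-4-(methoxymethoxy)-5-methyl-2-oxo-2H-pyran-3-yl]-5,7-bis(methoxymethoxy)-8-(3-methylbut-2-en-1-yl)-2-phenyl-2,3-dihydro-4H-chromen-4-one | CCc1oc(=O)c(-c2c(OCOC)c(CC=C(C)C)c3c(c2OCOC)C(=O)C[C@@H](c2ccccc2)O3)c(OCOC)c1C | intermediate
27 | (2S)-6-(6-ethyl-4-hydroxy-5-methyl-2-oxo-2H-pyran-3-yl)-5,7-dihydroxy-8-(3-methylbut-2-en-1-yl)-2-phenyl-2,3-dihydro-4H-chromen-4-one | CCc1oc(=O)c(-c2c(O)c(CC=C(C)C)c3c(c2O)C(=O)C[C@@H](c2ccccc2)O3)c(O)c1C | target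

**Count and risks**
Total steps: 15. Longest linear sequence: 9 steps (8 → 9 → 12 → 13 → 17 → 20 → 21 → 22 → 26 → 27; the pyranone branch 1 → 7 joining at step 11 is equally long).

Step 14 (new method) is the most likely to fail. The primary radical may take hydrogen before it rearranges, the phenyl group may shift instead of the acyl group, the thiol may be consumed by thiol–ene addition to the prenyl group, and the hydrogen transfer may show poor facial selectivity or lose it through reversible abstraction at C2. The fallback sets out from 22 and comes back at 26. Bu3SnH (syringe pump) and AIBN in benzene at 80 °C, the classical Dowd–Beckwith conditions, should give the racemic protected flavanone F1. Kinetic resolution by Noyori-type asymmetric transfer hydrogenation (RuCl(p-cymene)[(R,R)-TsDPEN], HCO2H/Et3N, EtOAc, rt; catalyst enantiomer chosen so that the 2R ketone reacts fast, by analogy with known flavanone resolutions) should convert the 2R enantiomer into the cis-(2R,4R)-flavan-4-ol F2 and leave 26, which is separated by chromatography.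

Step 11 is the next risk. Transmetalation and reductive elimination may be slow at a bond flanked by three alkoxy groups and a carbonyl, so that protodezincation wins; the lithium alkoxide may be oxidised at palladium; and the prenyl CH2 may be deprotonated in competition with the ring. The fallback sets out from 17 and comes back at 20, and replaces the palladium coupling by ligand coupling at tetravalent lead (Pinhey arylation), which is known to favour 2,6-dialkoxyaryl groups and 4-hydroxy-pyranone-type enols. 17 is silylated (TBSCl, imidazole, DMF) to the silyl ether F3, lithiated (n-BuLi, THF, 0 °C) and quenched with B(OMe)3 to give the boronic acid F4. Boron–lead exchange (Pb(OAc)4, Hg(OAc)2 cat., CHCl3, rt) gives the aryllead triacetate F5, which is not isolated. The unbrominated pyranone 5 and pyridine are added (40 °C) to give the 3-aryl-4-hydroxypyranone F6; MOMCl/i-Pr2NEt gives the MOM ether F7, and Bu4NF in THF frees 20.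

Step 10 is the third risk. The phenoxide may deactivate the aldehyde towards the semi-stabilised ylide, the ring closure at the benzylic carbon may stall, or the product may dehydrate to the 2-phenylbenzofuran. The fallback sets out from 13 and comes back at 22, so it also bypasses the enolate alkylation of step 13. 13 with methyl 2-bromo-2-phenylacetate and K2CO3 in DMF undergoes phenol O-alkylation and intramolecular aldol addition of the ester enolate to the aldehyde, giving methyl 3-hydroxy-4,6-bis(methoxymethoxy)-7-prenyl-2-phenyl-2,3-dihydrobenzofuran-2-carboxylate F8, in which C2 is already quaternary. LiAlH4 (THF, 0 °C) gives the diol F9. Lithiation (n-BuLi, 3.3 equiv), ZnCl2 and Negishi coupling with 7 as in step 11 give the pyranonyl diol F10. MnO2 (CH2Cl2) oxidises only the benzylic alcohol to the hydroxymethyl ketone F11, and an Appel reaction (PPh3, I2, imidazole, toluene, 60 °C) gives 22.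

**Further compounds**
F1 | step 14 | racemic 6-[6-ethyl-4-(methoxymethoxy)-5-methyl-2-oxo-2H-pyran-3-yl]-5,7-bis(methoxymethoxy)-8-(3-methylbut-2-en-1-yl)-2-phenyl-2,3-dihydro-4H-chromen-4-one | CCc1oc(=O)c(-c2c(OCOC)c(CC=C(C)C)c3c(c2OCOC)C(=O)CC(c2ccccc2)O3)c(OCOC)c1C
F2 | step 14 | (2R,4R)-cis-flavan-4-ol from the 2R ketone (same substituents as 26) | CCc1oc(=O)c(-c2c(OCOC)c(CC=C(C)C)c3c(c2OCOC)[C@H](O)C[C@H](c2ccccc2)O3)c(OCOC)c1C
F3 | step 11 | tert-butyldimethylsilyl ether of 17 (racemic; one enantiomer drawn) | CC(C)(C)[Si](C)(C)O[C@@H]1c2c(OCOC)cc(OCOC)c(CC=C(C)C)c2O[C@H]1c1ccccc1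
F4 | step 11 | C5 boronic acid of F3 | CC(C)(C)[Si](C)(C)O[C@@H]1c2c(OCOC)c(B(O)O)c(OCOC)c(CC=C(C)C)c2O[C@H]1c1ccccc1
F5 | step 11 | C5 aryllead triacetate of F3 | CC(C)(C)[Si](C)(C)O[C@@H]1c2c(OCOC)c([Pb](OC(C)=O)(OC(C)=O)OC(C)=O)c(OCOC)c(CC=C(C)C)c2O[C@H]1c1ccccc1
F6 | step 11 | silyl ether of 20 with free pyranone 4-hydroxyl | CC(C)(C)[Si](C)(C)O[C@@H]1c2c(OCOC)c(-c3c(O)c(C)c(CC)oc3=O)c(OCOC)c(CC=C(C)C)c2O[C@H]1c1ccccc1
F7 | step 11 | tert-butyldimethylsilyl ether of 20 | CC(C)(C)[Si](C)(C)O[C@@H]1c2c(OCOC)c(-c3c(OCOC)c(C)c(CC)oc3=O)c(OCOC)c(CC=C(C)C)c2O[C@H]1c1ccccc1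
F8 | step 10 | methyl 3-hydroxy-4,6-bis(methoxymethoxy)-7-(3-methylbut-2-en-1-yl)-2-phenyl-2,3-dihydro-1-benzofuran-2-carboxylate (racemic, diastereomer mixture) | COC(=O)C1(c2ccccc2)Oc2c(CC=C(C)C)c(OCOC)cc(OCOC)c2C1O
F9 | step 10 | 2-(hydroxymethyl)-4,6-bis(methoxymethoxy)-7-(3-methylbut-2-en-1-yl)-2-phenyl-2,3-dihydro-1-benzofuran-3-ol (racemic, diastereomer mixture) | OCC1(c2ccccc2)Oc2c(CC=C(C)C)c(OCOC)cc(OCOC)c2C1O
F10 | step 10 | 6-ethyl-3-[3-hydroxy-2-(hydroxymethyl)-4,6-bis(methoxymethoxy)-7-(3-methylbut-2-en-1-yl)-2-phenyl-2,3-dihydro-1-benzofuran-5-yl]-4-(methoxymethoxy)-5-methyl-2H-pyran-2-one (racemic, diastereomer mixture) | OCC1(c2ccccc2)Oc2c(CC=C(C)C)c(OCOC)c(-c3c(OCOC)c(C)c(CC)oc3=O)c(OCOC)c2C1O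
F11 | step 10 | 6-ethyl-3-[2-(hydroxymethyl)-4,6-bis(methoxymethoxy)-7-(3-methylbut-2-en-1-yl)-3-oxo-2-phenyl-2,3-dihydro-1-benzofuran-5-yl]-4-(methoxymethoxy)-5-methyl-2H-pyran-2-one (racemic) | OCC1(c2ccccc2)Oc2c(CC=C(C)C)c(OCOC)c(-c3c(OCOC)c(C)c(CC)oc3=O)c(OCOC)c2C1=O
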